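**Retrosynthetic overview**

1. The target is reached from its pentabenzyl ether by hydrogenolysis; all five phenol protecting groups are benzyl from the start.
2. The strategy rests on the O1–C8a bond of ring C. C8a lies between C8 (bearing the (R)-1-arylethyl arm) and C4a (bearing C4=O) and is meta to O5 and O7. A fluorine kept from 1,3,5-trifluorobenzene marks this carbon, steers lithiation to both neighbouring carbons, and is finally displaced by the oxygen of a 2-benzyloxy-1,3-diketone enolate (SNAr).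
3. The diketone comes from C-aroylation of an aryl benzyloxymethyl ketone enolate (C2–C3 bond, flavone numbering); the ketone comes from ortho-lithiation and Weinreb acylation (C4–C4a bond).
4. The (R)-1,1-diarylethane comes from iridium-catalysed asymmetric hydrogenation of a 1,1-diarylethene, made by adding ortho-lithiated 1,3-bis(benzyloxy)-5-fluorobenzene to O-benzylacetosyringone and dehydrating.
5. Ring order: ring A, ring B and the syringyl ring are bought as arenes; ring C is the only ring formed, in the key step.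

Key step: step 10

Remark: which antipode of the P,N ligand delivers the (R)-alkane in step 5 cannot be assigned in advance; the (S)-ligand is written, and its mirror image is used if the first run proves to give the (S)-alkane.

**Route**

Step 1
Reactants: 1 1,3,5-trifluorobenzene
Product: 3 1,3-bis(benzyloxy)-5-fluorobenzene, via 1-(benzyloxy)-3,5-difluorobenzene 2 (not isolated)
Conditions: BnOH (2.2 equiv), NaH (2.3 equiv), NMP, 0 → 100 °C
Reagents that add atoms: benzyl alcohol, OCc1ccccc1
Why: Twofold SNAr by sodium benzyloxide, in which each alkoxy group enters meta to the remaining fluorines so that the second displacement still proceeds on heating while the third is much slower and leaves one fluorine as the marker for O1.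

Step 2
Reactants: 4 acetosyringone
Product: 5 1-[4-(benzyloxy)-3,5-dimethoxyphenyl]ethan-1-one
Conditions: BnBr, K2CO3, DMF, 60 °C
Reagents that add atoms: benzyl bromide, BrCc1ccccc1
Why: Williamson ether synthesis on the only phenol.

Step 3
Reactants: 3 1,3-bis(benzyloxy)-5-fluorobenzene; 5 1-[4-(benzyloxy)-3,5-dimethoxyphenyl]ethan-1-one
Product: 7 1-[2,4-bis(benzyloxy)-6-fluorophenyl]-1-[4-(benzyloxy)-3,5-dimethoxyphenyl]ethan-1-ol (racemic), via aryllithium 6 (not isolated)
Conditions: n-BuLi (1.05 equiv), THF, −78 °C; then 5, −78 °C; aq. NH4Cl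
Reagents that add atoms: none
Why: Directed ortho-lithiation at the C–H flanked by fluorine and benzyloxy (the most acidic site, two equivalent positions) followed by 1,2-addition to the ketone at a temperature below loss of LiF to the aryne; the carbinol centre forms racemic and is removed in step 4.

Step 4
Reactants: 7 1-[2,4-bis(benzyloxy)-6-fluorophenyl]-1-[4-(benzyloxy)-3,5-dimethoxyphenyl]ethan-1-ol
Product: 8 1-[2,4-bis(benzyloxy)-6-fluorophenyl]-1-[4-(benzyloxy)-3,5-dimethoxyphenyl]ethene
Conditions: p-TsOH·H2O (2 mol%), toluene, 40 °C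
Reagents that add atoms: none
Why: Acid-catalysed E1 dehydration of a tertiary doubly benzylic alcohol, in which the methyl group is the only source of a β-hydrogen so a single alkene can form.

Step 5
Reactants: 8 1-[2,4-bis(benzyloxy)-6-fluorophenyl]-1-[4-(benzyloxy)-3,5-dimethoxyphenyl]ethene
Product: 9 (R)-1-[2,4-bis(benzyloxy)-6-fluorophenyl]-1-[4-(benzyloxy)-3,5-dimethoxyphenyl]ethane
Conditions: H2 (5 bar), [Ir(cod)((S)-tBu-PHOX)][B(3,5-(CF3)2C6H3)4] (2 mol%), CH2Cl2, rt
Reagents that add atoms: none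
Why: Iridium-catalysed asymmetric hydrogenation of a 1,1-diarylethene with a cationic P,N-ligated catalyst, in which the 2,6-disubstituted ring A is twisted out of the alkene plane while the 3,5-dimethoxyaryl ring stays coplanar, so the chiral ligand can tell the two aryl groups apart and selects the alkene face that gives the (R) centre; benzyl ethers and the C–F bond are inert to this homogeneous catalyst.

Step 6
Reactants: 10 benzyloxyacetyl chloride
Product: 11 2-(benzyloxy)-N-methoxy-N-methylacetamide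
Conditions: MeNH(OMe)·HCl, Et3N (2.2 equiv), CH2Cl2, 0 °C → rt
Reagents that add atoms: N,O-dimethylhydroxylamine hydrochloride, CNOC.Cl
Why: N-Acylation of the hydroxylamine by the acid chloride gives the Weinreb amide.

Step 7
Reactants: 9 (R)-1-[2,4-bis(benzyloxy)-6-fluorophenyl]-1-[4-(benzyloxy)-3,5-dimethoxyphenyl]ethane; 11 2-(benzyloxy)-N-methoxy-N-methylacetamide
Product: 13 2-(benzyloxy)-1-{4,6-bis(benzyloxy)-3-[(1R)-1-(4-benzyloxy-3,5-dimethoxyphenyl)ethyl]-2-fluorophenyl}ethan-1-one, via aryllithium 12 (not isolated)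
Conditions: n-BuLi (1.05 equiv), THF, −78 °C; then 11, −78 → −40 °C; aq. NH4Cl
Reagents that add atoms: none
Why: Second directed ortho-lithiation at the one remaining C–H flanked by fluorine and benzyloxy (kinetically far faster at −78 °C than removal of the hindered doubly benzylic methine hydrogen, so the (R) centre should be kept) followed by Weinreb ketone synthesis, which stops at the ketone.

Step 8
Reactants: 14 4-(benzyloxy)-3-methoxybenzoic acid
Product: 15 4-(benzyloxy)-3-methoxybenzoyl chloride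
Conditions: (COCl)2, DMF (cat.), CH2Cl2, 0 °C → rt; used crude
Reagents that add atoms: oxalyl chloride, O=C(Cl)C(Cl)=O
Why: Acid chloride formation through the chloroiminium species generated from DMF and oxalyl chloride.

Step 9
Reactants: 13 2-(benzyloxy)-1-{4,6-bis(benzyloxy)-3-[(1R)-1-(4-benzyloxy-3,5-dimethoxyphenyl)ethyl]-2-fluorophenyl}ethan-1-one; 15 4-(benzyloxy)-3-methoxybenzoyl chloride
Product: 17 2-(benzyloxy)-1-{4,6-bis(benzyloxy)-3-[(1R)-1-(4-benzyloxy-3,5-dimethoxyphenyl)ethyl]-2-fluorophenyl}-3-[4-(benzyloxy)-3-methoxyphenyl]propane-1,3-dione, via lithium enolate 16 (not isolated)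
Conditions: LiN(SiMe3)2 (2.1 equiv), THF–toluene, −78 °C; then 15, −78 → 0 °C; AcOH quench
Reagents that add atoms: none
Why: Crossed Claisen-type C-aroylation of the chelated lithium enolate formed at the only enolisable position, with the second equivalent of base holding the more acidic diketone as its lithium salt so that it is not acylated again; the new C2 centre forms as a mixture of epimers and enol, which does not matter because C2 becomes sp2 in step 10.

Step 10
Reactants: 17 2-(benzyloxy)-1-{4,6-bis(benzyloxy)-3-[(1R)-1-(4-benzyloxy-3,5-dimethoxyphenyl)ethyl]-2-fluorophenyl}-3-[4-(benzyloxy)-3-methoxyphenyl]propane-1,3-dione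
Product: 19 3,5,7-tris(benzyloxy)-2-[4-(benzyloxy)-3-methoxyphenyl]-8-[(1R)-1-(4-benzyloxy-3,5-dimethoxyphenyl)ethyl]-4H-chromen-4-one, via caesium enolate 18 (not isolated)
Conditions: Cs2CO3 (1.5 equiv), dry DMF, 80 °C
Reagents that add atoms: none
Why: Cs2CO3 removes the C2 hydrogen of the diketone to give the delocalised enolate 18, whose oxygen on the ring B side adds to the fluorine-bearing carbon C8a; the resulting Meisenheimer adduct passes its charge to the C4 carbonyl on the neighbouring C4a, and loss of fluoride restores ring A and leaves the pyranone (addition–elimination SNAr). The closest known reaction is the base-mediated cyclisation of 1-(2-fluoroaryl)-1,3-diketones to chromones and flavones. Ring C closes by a six-membered intramolecular attack on aromatic C8a, 6-exo-trig when the C8a=C8 bond of ring A is taken as the π bond that is broken, with fluoride leaving outside the new ring. No stereocentre is formed, and the (R) centre is not touched because its C–H is not conjugated with the carbonyl and is far too weakly acidic for carbonate. The step needs O-arylation in preference to C-arylation and substitution at C8a only: ring size secures the first, since the central carbon and the other oxygen could reach C8a only through four-membered rings. The single fluorine secures the second, and because it sits meta to both benzyloxy groups they do not push electron density onto the ring positions that take up the negative charge.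

Step 11
Reactants: 19 3,5,7-tris(benzyloxy)-2-[4-(benzyloxy)-3-methoxyphenyl]-8-[(1R)-1-(4-benzyloxy-3,5-dimethoxyphenyl)ethyl]-4H-chromen-4-one
Product: 20 3,5,7-trihydroxy-2-(4-hydroxy-3-methoxyphenyl)-8-[(1R)-1-(4-hydroxy-3,5-dimethoxyphenyl)ethyl]-4H-chromen-4-one
Conditions: H2 (1 atm), Pd/C (10%), THF–MeOH (1:1), rt
Reagents that add atoms: none
Why: Catalytic hydrogenolysis of the five O-benzyl ethers, which leaves the methyl ethers, the flavonol C2=C3 bond and the C–C bonds at the benzylic stereocentre intact under these mild conditions.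

**Compound list**

1 | 1,3,5-trifluorobenzene | Fc1cc(F)cc(F)c1 | starting material
2 | 1-(benzyloxy)-3,5-difluorobenzene | Fc1cc(F)cc(OCc2ccccc2)c1 | intermediate (not isolated)
3 | 1,3-bis(benzyloxy)-5-fluorobenzene | Fc1cc(OCc2ccccc2)cc(OCc2ccccc2)c1 | intermediate
4 | acetosyringone, 1-(4-hydroxy-3,5-dimethoxyphenyl)ethan-1-one | CC(=O)c1cc(OC)c(O)c(OC)c1 | starting material
5 | 1-[4-(benzyloxy)-3,5-dimethoxyphenyl]ethan-1-one | CC(=O)c1cc(OC)c(OCc2ccccc2)c(OC)c1 | intermediate
6 | [2,4-bis(benzyloxy)-6-fluorophenyl]lithium | [Li]c1c(F)cc(OCc2ccccc2)cc1OCc1ccccc1 | intermediate (not isolated)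
7 | 1-[2,4-bis(benzyloxy)-6-fluorophenyl]-1-[4-(benzyloxy)-3,5-dimethoxyphenyl]ethan-1-ol (racemic) | CC(O)(c1c(F)cc(OCc2ccccc2)cc1OCc1ccccc1)c1cc(OC)c(OCc2ccccc2)c(OC)c1 | intermediate
8 | 1-[2,4-bis(benzyloxy)-6-fluorophenyl]-1-[4-(benzyloxy)-3,5-dimethoxyphenyl]ethene | C=C(c1c(F)cc(OCc2ccccc2)cc1OCc1ccccc1)c1cc(OC)c(OCc2ccccc2)c(OC)c1 | intermediate
9 | (R)-1-[2,4-bis(benzyloxy)-6-fluorophenyl]-1-[4-(benzyloxy)-3,5-dimethoxyphenyl]ethane | Fc1cc(OCc2ccccc2)cc(OCc2ccccc2)c1[C@H](C)c1cc(OC)c(OCc2ccccc2)c(OC)c1 | intermediate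
10 | benzyloxyacetyl chloride | O=C(Cl)COCc1ccccc1 | starting material
11 | 2-(benzyloxy)-N-methoxy-N-methylacetamide | CON(C)C(=O)COCc1ccccc1 | intermediate
12 | {4,6-bis(benzyloxy)-3-[(1R)-1-(4-benzyloxy-3,5-dimethoxyphenyl)ethyl]-2-fluorophenyl}lithium | Fc1c([Li])c(OCc2ccccc2)cc(OCc2ccccc2)c1[C@H](C)c1cc(OC)c(OCc2ccccc2)c(OC)c1 | intermediate (not isolated)
13 | 2-(benzyloxy)-1-{4,6-bis(benzyloxy)-3-[(1R)-1-(4-benzyloxy-3,5-dimethoxyphenyl)ethyl]-2-fluorophenyl}ethan-1-one | Fc1c(C(=O)COCc2ccccc2)c(OCc2ccccc2)cc(OCc2ccccc2)c1[C@H](C)c1cc(OC)c(OCc2ccccc2)c(OC)c1 | intermediate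
14 | 4-(benzyloxy)-3-methoxybenzoic acid | COc1cc(C(=O)O)ccc1OCc1ccccc1 | starting material
15 | 4-(benzyloxy)-3-methoxybenzoyl chloride | COc1cc(C(=O)Cl)ccc1OCc1ccccc1 | intermediate
16 | lithium enolate of ketone 13 | Fc1c(C(O[Li])=COCc2ccccc2)c(OCc2ccccc2)cc(OCc2ccccc2)c1[C@H](C)c1cc(OC)c(OCc2ccccc2)c(OC)c1 | intermediate (not isolated)
17 | 2-(benzyloxy)-1-{4,6-bis(benzyloxy)-3-[(1R)-1-(4-benzyloxy-3,5-dimethoxyphenyl)ethyl]-2-fluorophenyl}-3-[4-(benzyloxy)-3-methoxyphenyl]propane-1,3-dione (keto form; C2 epimers and enol) | COc1cc(C(=O)C(OCc2ccccc2)C(=O)c2c(F)c([C@H](C)c3cc(OC)c(OCc4ccccc4)c(OC)c3)c(OCc3ccccc3)cc2OCc2ccccc2)ccc1OCc1ccccc1 | intermediate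
18 | caesium enolate of diketone 17 | COc1cc(C([O-])=C(OCc2ccccc2)C(=O)c2c(F)c([C@H](C)c3cc(OC)c(OCc4ccccc4)c(OC)c3)c(OCc3ccccc3)cc2OCc2ccccc2)ccc1OCc1ccccc1.[Cs+] | intermediate (not isolated)
19 | 3,5,7-tris(benzyloxy)-2-[4-(benzyloxy)-3-methoxyphenyl]-8-[(1R)-1-(4-benzyloxy-3,5-dimethoxyphenyl)ethyl]-4H-chromen-4-one | COc1cc(-c2oc3c([C@H](C)c4cc(OC)c(OCc5ccccc5)c(OC)c4)c(OCc4ccccc4)cc(OCc4ccccc4)c3c(=O)c2OCc2ccccc2)ccc1OCc1ccccc1 | intermediate
20 | 3,5,7-trihydroxy-2-(4-hydroxy-3-methoxyphenyl)-8-[(1R)-1-(4-hydroxy-3,5-dimethoxyphenyl)ethyl]-4H-chromen-4-one | COc1cc(-c2oc3c([C@H](C)c4cc(OC)c(O)c(OC)c4)c(O)cc(O)c3c(=O)c2O)ccc1O | target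

**Step count**

Total: 11 steps. Longest linear sequence: 8 steps (steps 1, 3, 4, 5, 7, 9, 10, 11, from 1,3,5-trifluorobenzene).

**Steps most likely to fail**

Step 10 (key step). The hindered, delocalised enolate may add too slowly to an electron-rich ring whose aroyl group is twisted out of conjugation, so that retro-Claisen cleavage of the diketone outruns ring closure. The fallback sets out from 17 and comes back at 19, making the same O1–C8a bond with a localised alkoxide at a lower oxidation level. NaBH4 in THF–MeOH should reduce both carbonyls to give 2-(benzyloxy)-1-{4,6-bis(benzyloxy)-3-[(1R)-1-(4-benzyloxy-3,5-dimethoxyphenyl)ethyl]-2-fluorophenyl}-3-[4-(benzyloxy)-3-methoxyphenyl]propane-1,3-diol F1 as a diastereomer mixture. KH in DMF should then close the chroman by alkoxide SNAr at the same C–F carbon; only the hydroxyl on the ring B side can form a six-membered ring. This gives 3,5,7-tris(benzyloxy)-2-[4-(benzyloxy)-3-methoxyphenyl]-8-[(1R)-1-(4-benzyloxy-3,5-dimethoxyphenyl)ethyl]chroman-4-ol F2. Dess–Martin oxidation gives the corresponding 3-benzyloxychroman-4-one F3, and aerobic dehydrogenation with Pd(OCOCF3)2/DMSO/O2 in AcOH introduces the C2=C3 bond to give 19. The diastereomer mixtures converge because C2, C3 and C4 all end as sp2 carbons.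

Step 5. Facial selectivity may be poor, or the hindered alkene may convert incompletely. The fallback sets out from 5 and aryllithium 6 and comes back at 9, building the stereocentre by stereospecific lithiation–borylation. Noyori transfer hydrogenation of 5 with RuCl[(S,S)-TsDPEN](p-cymene) and HCO2H/Et3N should give (S)-1-[4-(benzyloxy)-3,5-dimethoxyphenyl]ethanol F4. N,N-Diisopropylcarbamoyl chloride and Et3N convert it into (S)-1-[4-(benzyloxy)-3,5-dimethoxyphenyl]ethyl N,N-diisopropylcarbamate F5. Aryllithium 6 is quenched with 2-isopropoxy-4,4,5,5-tetramethyl-1,3,2-dioxaborolane to give 2-[2,4-bis(benzyloxy)-6-fluorophenyl]-4,4,5,5-tetramethyl-1,3,2-dioxaborolane F6. F5 is deprotonated with s-BuLi in Et2O at −78 °C and treated with F6, and MgBr2/MeOH with warming triggers the 1,2-aryl shift. Boron enters with retention and the aryl group displaces the carbamate with inversion, giving 2-{(1R)-1-[2,4-bis(benzyloxy)-6-fluorophenyl]-1-[4-(benzyloxy)-3,5-dimethoxyphenyl]ethyl}-4,4,5,5-tetramethyl-1,3,2-dioxaborolane F7. Protodeboronation with CsF/H2O in dioxane, which proceeds with retention, should then give 9.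

Step 7. Metalation may occur at the wrong site (between the two benzyloxy groups, or at the doubly benzylic methine with erosion of configuration), or the hindered aryllithium may enolise amide 11 instead of adding to it. The fallback sets out from 9 and comes back at 13, replacing metalation by electrophilic substitution. Vilsmeier–Haack formylation (POCl3, DMF, then aq. NaOAc) should attack the open ring A position that is para to one benzyloxy group, ortho to the other and flanked only by fluorine; the position between the two benzyloxy groups and the syringyl positions next to the branched benzylic carbon are more hindered. This gives 4,6-bis(benzyloxy)-3-[(1R)-1-(4-benzyloxy-3,5-dimethoxyphenyl)ethyl]-2-fluorobenzaldehyde F8. Addition of (benzyloxymethyl)lithium, generated from tributyl[(benzyloxy)methyl]stannane and n-BuLi at −78 °C, gives 2-(benzyloxy)-1-{4,6-bis(benzyloxy)-3-[(1R)-1-(4-benzyloxy-3,5-dimethoxyphenyl)ethyl]-2-fluorophenyl}ethan-1-ol F9 as a mixture of carbinol epimers. Dess–Martin oxidation gives 13.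

**Further compounds**

F1 | step 10 | 2-(benzyloxy)-1-{4,6-bis(benzyloxy)-3-[(1R)-1-(4-benzyloxy-3,5-dimethoxyphenyl)ethyl]-2-fluorophenyl}-3-[4-(benzyloxy)-3-methoxyphenyl]propane-1,3-diol (diastereomer mixture) | COc1cc(C(O)C(OCc2ccccc2)C(O)c2c(F)c([C@H](C)c3cc(OC)c(OCc4ccccc4)c(OC)c3)c(OCc3ccccc3)cc2OCc2ccccc2)ccc1OCc1ccccc1
F2 | step 10 | 3,5,7-tris(benzyloxy)-2-[4-(benzyloxy)-3-methoxyphenyl]-8-[(1R)-1-(4-benzyloxy-3,5-dimethoxyphenyl)ethyl]chroman-4-ol (diastereomer mixture) | COc1cc(C2Oc3c([C@H](C)c4cc(OC)c(OCc5ccccc5)c(OC)c4)c(OCc4ccccc4)cc(OCc4ccccc4)c3C(O)C2OCc2ccccc2)ccc1OCc1ccccc1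
F3 | step 10 | 3,5,7-tris(benzyloxy)-2-[4-(benzyloxy)-3-methoxyphenyl]-8-[(1R)-1-(4-benzyloxy-3,5-dimethoxyphenyl)ethyl]chroman-4-one (C2/C3 diastereomer mixture) | COc1cc(C2Oc3c([C@H](C)c4cc(OC)c(OCc5ccccc5)c(OC)c4)c(OCc4ccccc4)cc(OCc4ccccc4)c3C(=O)C2OCc2ccccc2)ccc1OCc1ccccc1
F4 | step 5 | (S)-1-[4-(benzyloxy)-3,5-dimethoxyphenyl]ethanol | C[C@H](O)c1cc(OC)c(OCc2ccccc2)c(OC)c1
F5 | step 5 | (S)-1-[4-(benzyloxy)-3,5-dimethoxyphenyl]ethyl N,N-diisopropylcarbamate | C[C@H](OC(=O)N(C(C)C)C(C)C)c1cc(OC)c(OCc2ccccc2)c(OC)c1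
F6 | step 5 | 2-[2,4-bis(benzyloxy)-6-fluorophenyl]-4,4,5,5-tetramethyl-1,3,2-dioxaborolane | CC1(C)OB(c2c(F)cc(OCc3ccccc3)cc2OCc2ccccc2)OC1(C)C
F7 | step 5 | 2-{(1R)-1-[2,4-bis(benzyloxy)-6-fluorophenyl]-1-[4-(benzyloxy)-3,5-dimethoxyphenyl]ethyl}-4,4,5,5-tetramethyl-1,3,2-dioxaborolane | Fc1cc(OCc2ccccc2)cc(OCc2ccccc2)c1[C@](B3OC(C)(C)C(C)(C)O3)(C)c4cc(OC)c(OCc5ccccc5)c(OC)c4
F8 | step 7 | 4,6-bis(benzyloxy)-3-[(1R)-1-(4-benzyloxy-3,5-dimethoxyphenyl)ethyl]-2-fluorobenzaldehyde | O=Cc1c(F)c([C@H](C)c2cc(OC)c(OCc3ccccc3)c(OC)c2)c(OCc2ccccc2)cc1OCc1ccccc1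
F9 | step 7 | 2-(benzyloxy)-1-{4,6-bis(benzyloxy)-3-[(1R)-1-(4-benzyloxy-3,5-dimethoxyphenyl)ethyl]-2-fluorophenyl}ethan-1-ol (carbinol epimers) | OC(COCc1ccccc1)c1c(F)c([C@H](C)c2cc(OC)c(OCc3ccccc3)c(OC)c2)c(OCc2ccccc2)cc1OCc1ccccc1
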